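**Plan**

- Cuts: the diene bond between the methyl-bearing carbon and the E-olefin (Suzuki–Miyaura), the two epoxide C–O bonds (directed epoxidation), the side-chain bond C1'–C2' (alkynylation of a ring B aldehyde), and in ring B both bonds that join an arm-bearing olefinic carbon to a carbinol carbon; ring A is cut at the bond made by an epoxy-olefin cyclisation.
- Enabling feature: without the epoxide oxygen and the side chain, ring B (C1 epoxide carbon with the side chain, C2 carbinol, C3=C4(CH2OH), C5 carbinol, C6 epoxide CH) is a cis-3,6-dioxygenated cyclohexa-1,4-diene with one-carbon arms. A C2 axis maps C1 onto C4, C2 onto C5 and C6 onto C3, so the ring is the head-to-tail dimer of one C4 unit, (Z)-3-iodo-4-silyloxybut-2-enal.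
- Forward: butynediol → Z-iodoenal → nickel/chromium cyclodimerisation, whose second C–C bond (C1–C2) closes ring B → silylation, release of one of the two homotopic CH2O arms, aldehyde → propynyl carbinol → Z-iodoalkene → epoxide. Ring A comes from cyclisation of (R)-6,7-epoxygeranyl acetate and is taken to an E-alkenylboronate; Suzuki union and desilylation finish the route.
- Stereochemistry: both ring B carbinols from the chiral chromium catalyst (two like-sense additions give the cis, C2 diol); C1' from zinc–ProPhenol alkynylation; the epoxide from hydroxyl-directed vanadium epoxidation anti to both ring silyl ethers; the Z olefin from trans-hydroalumination/iodination, the E olefin from Takai–Utimoto olefination; ring A from Shi epoxidation and a chair cyclisation (OH and side chain cis).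

Key step: step 4

Assumption: the enantiomer of the chromium ligand in step 4 is chosen so that 8 is formed as drawn. Every other chiral catalyst is named as the antipode that the usual facial model predicts for the configuration drawn in the compound list; if a catalyst favoured the other face, its mirror-image form would be used.

**Route**

Step 1
Reactants: 1 but-2-yne-1,4-diol
Product: 2 4-{[tert-butyl(dimethyl)silyl]oxy}but-2-yn-1-ol
Conditions: NaH (1.0 equiv), THF, 0 °C; then TBSCl (1.0 equiv), rt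
Reagents that add atoms: tert-butyldimethylsilyl chloride, CC(C)(C)[Si](C)(C)Cl
Why: O-silylation of a symmetric diol through its monosodium alkoxide should stop at the mono ether because only one alkoxide is formed per molecule.

Step 2
Reactants: 2 4-{[tert-butyl(dimethyl)silyl]oxy}but-2-yn-1-ol
Product: 4 (2Z)-4-{[tert-butyl(dimethyl)silyl]oxy}-3-iodobut-2-en-1-ol, via cyclic alkenylaluminate 3 (not isolated)
Conditions: NaAlH2(OCH2CH2OMe)2 (Red-Al), THF, 0 °C; then I2, THF, −78 °C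
Reagents that add atoms: iodine, I-I
Why: Hydroxyl-directed trans-hydroalumination of the propargylic alcohol puts hydride on the proximal and aluminium on the distal alkyne carbon in a five-membered aluminate, and iodinolysis with retention should give the Z-iodoalkene with iodine cis to CH2OH.

Step 3
Reactants: 4 (2Z)-4-{[tert-butyl(dimethyl)silyl]oxy}-3-iodobut-2-en-1-ol
Product: 5 (2Z)-4-{[tert-butyl(dimethyl)silyl]oxy}-3-iodobut-2-enal
Conditions: activated MnO2 (excess), CH2Cl2, rt, dark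
Reagents that add atoms: none
Why: Allylic oxidation with MnO2 is selective for the allylic alcohol and mild enough to keep the Z geometry of the β-iodoenal.

Step 4
Reactants: 5 (2Z)-4-{[tert-butyl(dimethyl)silyl]oxy}-3-iodobut-2-enal (two molecules)
Product: 8 (1S,4S)-2,5-bis({[tert-butyl(dimethyl)silyl]oxy}methyl)cyclohexa-2,5-diene-1,4-diol, via open-chain iodo dienal silyl ether 6 (not isolated), via cyclic bis(trimethylsilyl) ether 7 (not isolated)
Conditions: CrCl2 (10 mol%) with 4-isopropyl-2-(2-methanesulfonamido-3-methylphenyl)-4,5-dihydrooxazole (enantiomer giving the S,S diol) and proton sponge; NiCl2 with 2,9-dimethyl-1,10-phenanthroline (2 mol%); Mn powder; TMSCl; MeCN, rt, slow addition of 5 (about 0.02 M); then K2CO3, MeOH, 0 °C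
Reagents that add atoms: none
Why: Proposed new method: zerovalent nickel inserts into the C–I bond of 5, the alkenyl group passes to trivalent chromium and adds 1,2 to the aldehyde of a second molecule, and TMSCl silylates the chromium alkoxide (this releases chromium for reduction by Mn and keeps the Z-4-hydroxy-enal from closing to a lactol or furan) to give 6, after which the same sequence at the remaining C–I bond closes the ring onto the remaining aldehyde. The closest known reaction type is the catalytic asymmetric Nozaki–Hiyama–Kishi alkenylation of aldehydes, here run twice on one bifunctional monomer as a head-to-tail cyclodimerisation. The six-membered ring closes in the 6-exo-trig mode by forming the bond between the CH2OTBS-bearing alkenyl carbon (the later epoxide carbon C1) and the aldehyde carbon (the later carbinol C2). Both new carbinol centres are set by the chiral chromium sulfonamide complex (catalyst control), and in the closure the A(1,2) strain between each ring oxygen substituent and the neighbouring CH2OTBS group favours the diaxial boat that leads to the cis diol. The step needs cyclodimer over oligomer and homochiral (cis, C2) over heterochiral (trans, meso) coupling: the two Z double bonds of 6 hold the iodoalkene and the aldehyde within bonding distance, and two like-sense additions give only the S,S diol while a wrong-sense event gives the separable meso isomer, so the enantiomeric purity of 8 should exceed that of a single addition (Horeau-type amplification).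

Step 5
Reactants: 8 (1S,4S)-2,5-bis({[tert-butyl(dimethyl)silyl]oxy}methyl)cyclohexa-2,5-diene-1,4-diol
Product: 9 (3S,6S)-3,6-bis{[tert-butyl(dimethyl)silyl]oxy}-1,4-bis({[tert-butyl(dimethyl)silyl]oxy}methyl)cyclohexa-1,4-diene
Conditions: TBSOTf, 2,6-lutidine, CH2Cl2, −78 °C
Reagents that add atoms: tert-butyldimethylsilyl triflate, CC(C)(C)[Si](C)(C)OS(=O)(=O)C(F)(F)F
Why: Silyl triflate silylation under lutidine buffering protects the acid-sensitive bis-allylic carbinols without ionisation and installs the two bulky groups that later shield the lower ring face.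

Step 6
Reactants: 9 (3S,6S)-3,6-bis{[tert-butyl(dimethyl)silyl]oxy}-1,4-bis({[tert-butyl(dimethyl)silyl]oxy}methyl)cyclohexa-1,4-diene
Product: 10 [(3S,6S)-3,6-bis{[tert-butyl(dimethyl)silyl]oxy}-4-({[tert-butyl(dimethyl)silyl]oxy}methyl)cyclohexa-1,4-dien-1-yl]methanol
Conditions: HF·pyridine, pyridine, THF, 0 °C, stopped near half conversion; 9 and over-cleaved diol (after resilylation) recycled
Reagents that add atoms: none
Why: Buffered fluoride cleaves primary silyl ethers well before secondary ones, and because the two CH2OTBS arms are homotopic (C2 axis) either cleavage gives the same alcohol, so this desymmetrising mono-desilylation needs no site selectivity, only control of conversion.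

Step 7
Reactants: 10 [(3S,6S)-3,6-bis{[tert-butyl(dimethyl)silyl]oxy}-4-({[tert-butyl(dimethyl)silyl]oxy}methyl)cyclohexa-1,4-dien-1-yl]methanol
Product: 11 (3S,6S)-3,6-bis{[tert-butyl(dimethyl)silyl]oxy}-4-({[tert-butyl(dimethyl)silyl]oxy}methyl)cyclohexa-1,4-diene-1-carbaldehyde
Conditions: activated MnO2, CH2Cl2, rt
Reagents that add atoms: none
Why: Neutral allylic oxidation with MnO2 should give the enal without the base that could trigger aromatisation of the cyclohexadiene.

Step 8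
Reactants: 11 (3S,6S)-3,6-bis{[tert-butyl(dimethyl)silyl]oxy}-4-({[tert-butyl(dimethyl)silyl]oxy}methyl)cyclohexa-1,4-diene-1-carbaldehyde
Product: 12 (1S)-1-[(3S,6S)-3,6-bis{[tert-butyl(dimethyl)silyl]oxy}-4-({[tert-butyl(dimethyl)silyl]oxy}methyl)cyclohexa-1,4-dien-1-yl]but-2-yn-1-ol
Conditions: (S,S)-ProPhenol (20 mol%), Me2Zn, propyne, Ph3P=O (40 mol%), toluene, 0 °C
Reagents that add atoms: propyne, CC#C
Why: Zinc–ProPhenol catalysed enantioselective alkynylation of an α,β-unsaturated aldehyde should deliver the propynyl group to one aldehyde face under reagent control and so set the S carbinol centre of the side chain.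

Step 9
Reactants: 12 (1S)-1-[(3S,6S)-3,6-bis{[tert-butyl(dimethyl)silyl]oxy}-4-({[tert-butyl(dimethyl)silyl]oxy}methyl)cyclohexa-1,4-dien-1-yl]but-2-yn-1-ol
Product: 14 (1S,2Z)-1-[(3S,6S)-3,6-bis{[tert-butyl(dimethyl)silyl]oxy}-4-({[tert-butyl(dimethyl)silyl]oxy}methyl)cyclohexa-1,4-dien-1-yl]-3-iodobut-2-en-1-ol, via cyclic alkenylaluminate 13 (not isolated)
Conditions: NaAlH2(OCH2CH2OMe)2 (Red-Al), THF, 0 °C; then I2, −78 °C
Reagents that add atoms: iodine, I-I
Why: The same hydroxyl-directed trans-hydroalumination/iodinolysis should place iodine on the methyl-bearing carbon cis to the carbinol, which fixes the Z geometry of the later trisubstituted olefin; it is done before the epoxide exists because this hydride reagent opens 2,3-epoxy alcohols.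

Step 10
Reactants: 14 (1S,2Z)-1-[(3S,6S)-3,6-bis{[tert-butyl(dimethyl)silyl]oxy}-4-({[tert-butyl(dimethyl)silyl]oxy}methyl)cyclohexa-1,4-dien-1-yl]-3-iodobut-2-en-1-ol
Product: 15 (1S,2Z)-1-[(1S,2S,5R,6S)-2,5-bis{[tert-butyl(dimethyl)silyl]oxy}-4-({[tert-butyl(dimethyl)silyl]oxy}methyl)-7-oxabicyclo[4.1.0]hept-3-en-1-yl]-3-iodobut-2-en-1-ol
Conditions: VO(acac)2 (5 mol%), t-BuOOH, CH2Cl2, 0 °C
Reagents that add atoms: tert-butyl hydroperoxide, CC(C)(C)OO
Why: In this hydroxyl-directed vanadium epoxidation the free carbinol should deliver oxygen to the adjacent ring olefin (the iodoalkene is electron-poor and strained in the directing conformer, the other ring olefin has no free hydroxyl) on the face anti to both ring OTBS groups, which is also the erythro face favoured by A(1,2) strain, so the epoxide is set trans to both ring oxygens.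

Step 11
Reactants: 16 geranyl acetate [(2E)-3,7-dimethylocta-2,6-dien-1-yl acetate]
Product: 17 (2E)-5-[(2R)-3,3-dimethyloxiran-2-yl]-3-methylpent-2-en-1-yl acetate
Conditions: D-fructose-derived ketone catalyst (1,2:4,5-di-O-isopropylidene-D-erythro-hexo-2,3-diulo-2,6-pyranose, 30 mol%), KHSO5 (Oxone), K2CO3, Bu4NHSO4, MeCN/dimethoxymethane/borate buffer pH 10.5, 0 °C
Reagents that add atoms: potassium peroxymonosulfate, [K+].[O-]S(=O)(=O)OO
Why: Shi asymmetric epoxidation by the chiral dioxirane should attack only the electron-rich 6,7-olefin (the allylic acetate olefin is deactivated) and set the R epoxide.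

Step 12
Reactants: 17 (2E)-5-[(2R)-3,3-dimethyloxiran-2-yl]-3-methylpent-2-en-1-yl acetate
Product: 18 [(1S,5R)-5-hydroxy-2,6,6-trimethylcyclohex-2-en-1-yl]methyl acetate
Conditions: ZrCl4 (0.5 equiv), CH2Cl2, −78 to −20 °C; exocyclic olefin isomer removed on AgNO3-silica
Reagents that add atoms: none
Why: Lewis acid-promoted epoxy-olefin (cation–olefin) cyclisation through a chair transition state keeps the epoxide C–O bond (R carbinol), sets the new ring CH cis to the hydroxyl (both equatorial) and should end by proton loss to the endocyclic trisubstituted olefin.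

Step 13
Reactants: 18 [(1S,5R)-5-hydroxy-2,6,6-trimethylcyclohex-2-en-1-yl]methyl acetate
Product: 19 [(1S,5R)-2,6,6-trimethyl-5-(triethylsilyloxy)cyclohex-2-en-1-yl]methyl acetate
Conditions: TESOTf, 2,6-lutidine, CH2Cl2, −78 °C
Reagents that add atoms: triethylsilyl triflate, CC[Si](CC)(CC)OS(=O)(=O)C(F)(F)F
Why: Silyl triflate silylation of the hindered secondary alcohol prevents lactol and lactone formation with the cis one-carbon arm in the following oxidation.

Step 14
Reactants: 19 [(1S,5R)-2,6,6-trimethyl-5-(triethylsilyloxy)cyclohex-2-en-1-yl]methyl acetate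
Product: 20 [(1S,5R)-2,6,6-trimethyl-5-(triethylsilyloxy)cyclohex-2-en-1-yl]methanol
Conditions: K2CO3, MeOH, rt
Reagents that add atoms: none
Why: Base-catalysed transesterification removes the acetate and leaves the hindered secondary silyl ether in place.

Step 15
Reactants: 20 [(1S,5R)-2,6,6-trimethyl-5-(triethylsilyloxy)cyclohex-2-en-1-yl]methanol
Product: 21 (1S,5R)-2,6,6-trimethyl-5-(triethylsilyloxy)cyclohex-2-ene-1-carbaldehyde
Conditions: Dess–Martin periodinane, NaHCO3, CH2Cl2, 0 °C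
Reagents that add atoms: none
Why: Buffered Dess–Martin oxidation is neutral enough to avoid epimerisation of the α centre and migration of the β,γ double bond into conjugation.

Step 16
Reactants: 21 (1S,5R)-2,6,6-trimethyl-5-(triethylsilyloxy)cyclohex-2-ene-1-carbaldehyde
Product: 22 2-{(E)-2-[(1S,5R)-2,6,6-trimethyl-5-(triethylsilyloxy)cyclohex-2-en-1-yl]ethenyl}-4,4,5,5-tetramethyl-1,3,2-dioxaborolane
Conditions: Cl2CHB(pin), CrCl2, LiI, THF, rt
Reagents that add atoms: 2-(dichloromethyl)-4,4,5,5-tetramethyl-1,3,2-dioxaborolane, ClC(Cl)B1OC(C)(C)C(C)(C)O1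
Why: Takai–Utimoto olefination with the geminal dichromium boronate reagent should give the E-alkenylboronate under non-basic conditions that leave the α centre and the β,γ-olefin untouched.

Step 17
Reactants: 15 (1S,2Z)-1-[(1S,2S,5R,6S)-2,5-bis{[tert-butyl(dimethyl)silyl]oxy}-4-({[tert-butyl(dimethyl)silyl]oxy}methyl)-7-oxabicyclo[4.1.0]hept-3-en-1-yl]-3-iodobut-2-en-1-ol; 22 2-{(E)-2-[(1S,5R)-2,6,6-trimethyl-5-(triethylsilyloxy)cyclohex-2-en-1-yl]ethenyl}-4,4,5,5-tetramethyl-1,3,2-dioxaborolane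
Product: 23 (1S,2Z,4E)-1-[(1S,2S,5R,6S)-2,5-bis{[tert-butyl(dimethyl)silyl]oxy}-4-({[tert-butyl(dimethyl)silyl]oxy}methyl)-7-oxabicyclo[4.1.0]hept-3-en-1-yl]-3-methyl-5-[(1S,5R)-2,6,6-trimethyl-5-(triethylsilyloxy)cyclohex-2-en-1-yl]penta-2,4-dien-1-ol
Conditions: Pd(dppf)Cl2 (5 mol%), AsPh3, aq. K3PO4, DMF/THF, rt
Reagents that add atoms: none
Why: Suzuki–Miyaura coupling of an alkenyl iodide with an alkenylboronate proceeds with retention at both olefins and should give the 2Z,4E diene under mild base that the epoxy alcohol tolerates.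

Step 18
Reactants: 23 (1S,2Z,4E)-1-[(1S,2S,5R,6S)-2,5-bis{[tert-butyl(dimethyl)silyl]oxy}-4-({[tert-butyl(dimethyl)silyl]oxy}methyl)-7-oxabicyclo[4.1.0]hept-3-en-1-yl]-3-methyl-5-[(1S,5R)-2,6,6-trimethyl-5-(triethylsilyloxy)cyclohex-2-en-1-yl]penta-2,4-dien-1-ol
Product: 24 (1R,2S,5R,6S)-1-{(1S,2Z,4E)-1-hydroxy-5-[(1S,5R)-5-hydroxy-2,6,6-trimethylcyclohex-2-en-1-yl]-3-methylpenta-2,4-dien-1-yl}-4-(hydroxymethyl)-7-oxabicyclo[4.1.0]hept-3-ene-2,5-diol
Conditions: Bu4NF/AcOH (1:1), THF, rt to 40 °C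
Reagents that add atoms: none
Why: Fluoride desilylation buffered with acetic acid should remove all four silyl groups without free alkoxides, which avoids Payne rearrangement of the epoxy triol and ionisation of the dienylic carbinol.

**Compound list**

1 | but-2-yne-1,4-diol | OCC#CCO | starting material
2 | 4-{[tert-butyl(dimethyl)silyl]oxy}but-2-yn-1-ol | OCC#CCO[Si](C)(C)C(C)(C)C | intermediate
3 | sodium cyclic alkenylaluminate from 2 (aluminium bound to the alkoxide oxygen and to C-3, five-membered ring, two 2-methoxyethoxy ligands) | [Na+].COCCO[Al-]1(OCCOC)OCC=C1CO[Si](C)(C)C(C)(C)C | intermediate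
4 | (2Z)-4-{[tert-butyl(dimethyl)silyl]oxy}-3-iodobut-2-en-1-ol | OC/C=C(\I)CO[Si](C)(C)C(C)(C)C | intermediate
5 | (2Z)-4-{[tert-butyl(dimethyl)silyl]oxy}-3-iodobut-2-enal | O=C/C=C(\I)CO[Si](C)(C)C(C)(C)C | intermediate
6 | (2Z,4S,5Z)-7-{[tert-butyl(dimethyl)silyl]oxy}-3-({[tert-butyl(dimethyl)silyl]oxy}methyl)-6-iodo-4-(trimethylsilyloxy)hepta-2,5-dienal | O=C/C=C(CO[Si](C)(C)C(C)(C)C)\[C@@H](O[Si](C)(C)C)/C=C(\I)CO[Si](C)(C)C(C)(C)C | intermediate
7 | (3S,6S)-1,4-bis({[tert-butyl(dimethyl)silyl]oxy}methyl)-3,6-bis(trimethylsilyloxy)cyclohexa-1,4-diene | C[Si](C)(C)O[C@@H]1C(CO[Si](C)(C)C(C)(C)C)=C[C@H](O[Si](C)(C)C)C(CO[Si](C)(C)C(C)(C)C)=C1 | intermediate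
8 | (1S,4S)-2,5-bis({[tert-butyl(dimethyl)silyl]oxy}methyl)cyclohexa-2,5-diene-1,4-diol (cis, C2-symmetric) | O[C@@H]1C(CO[Si](C)(C)C(C)(C)C)=C[C@H](O)C(CO[Si](C)(C)C(C)(C)C)=C1 | intermediate
9 | (3S,6S)-3,6-bis{[tert-butyl(dimethyl)silyl]oxy}-1,4-bis({[tert-butyl(dimethyl)silyl]oxy}methyl)cyclohexa-1,4-diene | CC(C)(C)[Si](C)(C)O[C@@H]1C(CO[Si](C)(C)C(C)(C)C)=C[C@H](O[Si](C)(C)C(C)(C)C)C(CO[Si](C)(C)C(C)(C)C)=C1 | intermediate
10 | [(3S,6S)-3,6-bis{[tert-butyl(dimethyl)silyl]oxy}-4-({[tert-butyl(dimethyl)silyl]oxy}methyl)cyclohexa-1,4-dien-1-yl]methanol | CC(C)(C)[Si](C)(C)O[C@@H]1C(CO)=C[C@H](O[Si](C)(C)C(C)(C)C)C(CO[Si](C)(C)C(C)(C)C)=C1 | intermediate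
11 | (3S,6S)-3,6-bis{[tert-butyl(dimethyl)silyl]oxy}-4-({[tert-butyl(dimethyl)silyl]oxy}methyl)cyclohexa-1,4-diene-1-carbaldehyde | CC(C)(C)[Si](C)(C)O[C@@H]1C(C=O)=C[C@H](O[Si](C)(C)C(C)(C)C)C(CO[Si](C)(C)C(C)(C)C)=C1 | intermediate
12 | (1S)-1-[(3S,6S)-3,6-bis{[tert-butyl(dimethyl)silyl]oxy}-4-({[tert-butyl(dimethyl)silyl]oxy}methyl)cyclohexa-1,4-dien-1-yl]but-2-yn-1-ol | CC#C[C@H](O)C1=C[C@H](O[Si](C)(C)C(C)(C)C)C(CO[Si](C)(C)C(C)(C)C)=C[C@@H]1O[Si](C)(C)C(C)(C)C | intermediate
13 | sodium cyclic alkenylaluminate from 12 (aluminium bound to the carbinol oxygen and to the methyl-bearing olefinic carbon) | [Na+].COCCO[Al-]1(OCCOC)O[C@@H](C=C1C)C2=C[C@H](O[Si](C)(C)C(C)(C)C)C(CO[Si](C)(C)C(C)(C)C)=C[C@@H]2O[Si](C)(C)C(C)(C)C | intermediate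
14 | (1S,2Z)-1-[(3S,6S)-3,6-bis{[tert-butyl(dimethyl)silyl]oxy}-4-({[tert-butyl(dimethyl)silyl]oxy}methyl)cyclohexa-1,4-dien-1-yl]-3-iodobut-2-en-1-ol | I/C(C)=C\[C@H](O)C1=C[C@H](O[Si](C)(C)C(C)(C)C)C(CO[Si](C)(C)C(C)(C)C)=C[C@@H]1O[Si](C)(C)C(C)(C)C | intermediate
15 | (1S,2Z)-1-[(1S,2S,5R,6S)-2,5-bis{[tert-butyl(dimethyl)silyl]oxy}-4-({[tert-butyl(dimethyl)silyl]oxy}methyl)-7-oxabicyclo[4.1.0]hept-3-en-1-yl]-3-iodobut-2-en-1-ol | I/C(C)=C\[C@H](O)[C@]12O[C@H]1[C@H](O[Si](C)(C)C(C)(C)C)C(CO[Si](C)(C)C(C)(C)C)=C[C@@H]2O[Si](C)(C)C(C)(C)C | intermediate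
16 | geranyl acetate, (2E)-3,7-dimethylocta-2,6-dien-1-yl acetate | CC(C)=CCC/C(C)=C/COC(C)=O | starting material
17 | (2E)-5-[(2R)-3,3-dimethyloxiran-2-yl]-3-methylpent-2-en-1-yl acetate | CC(=O)OC/C=C(\C)CC[C@H]1OC1(C)C | intermediate
18 | [(1S,5R)-5-hydroxy-2,6,6-trimethylcyclohex-2-en-1-yl]methyl acetate (OH and CH2OAc cis) | CC1=CC[C@@H](O)C(C)(C)[C@H]1COC(C)=O | intermediate
19 | [(1S,5R)-2,6,6-trimethyl-5-(triethylsilyloxy)cyclohex-2-en-1-yl]methyl acetate | CC1=CC[C@@H](O[Si](CC)(CC)CC)C(C)(C)[C@H]1COC(C)=O | intermediate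
20 | [(1S,5R)-2,6,6-trimethyl-5-(triethylsilyloxy)cyclohex-2-en-1-yl]methanol | CC1=CC[C@@H](O[Si](CC)(CC)CC)C(C)(C)[C@H]1CO | intermediate
21 | (1S,5R)-2,6,6-trimethyl-5-(triethylsilyloxy)cyclohex-2-ene-1-carbaldehyde | CC1=CC[C@@H](O[Si](CC)(CC)CC)C(C)(C)[C@H]1C=O | intermediate
22 | 2-{(E)-2-[(1S,5R)-2,6,6-trimethyl-5-(triethylsilyloxy)cyclohex-2-en-1-yl]ethenyl}-4,4,5,5-tetramethyl-1,3,2-dioxaborolane | CC1=CC[C@@H](O[Si](CC)(CC)CC)C(C)(C)[C@H]1/C=C/B2OC(C)(C)C(C)(C)O2 | intermediate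
23 | (1S,2Z,4E)-1-[(1S,2S,5R,6S)-2,5-bis{[tert-butyl(dimethyl)silyl]oxy}-4-({[tert-butyl(dimethyl)silyl]oxy}methyl)-7-oxabicyclo[4.1.0]hept-3-en-1-yl]-3-methyl-5-[(1S,5R)-2,6,6-trimethyl-5-(triethylsilyloxy)cyclohex-2-en-1-yl]penta-2,4-dien-1-ol | CC1=CC[C@@H](O[Si](CC)(CC)CC)C(C)(C)[C@H]1/C=C/C(C)=C\[C@H](O)[C@]23O[C@H]2[C@H](O[Si](C)(C)C(C)(C)C)C(CO[Si](C)(C)C(C)(C)C)=C[C@@H]3O[Si](C)(C)C(C)(C)C | intermediate
24 | (1R,2S,5R,6S)-1-{(1S,2Z,4E)-1-hydroxy-5-[(1S,5R)-5-hydroxy-2,6,6-trimethylcyclohex-2-en-1-yl]-3-methylpenta-2,4-dien-1-yl}-4-(hydroxymethyl)-7-oxabicyclo[4.1.0]hept-3-ene-2,5-diol | CC1=CC[C@@H](O)C(C)(C)[C@H]1/C=C/C(C)=C\[C@H](O)[C@]12O[C@H]1[C@H](O)C(CO)=C[C@@H]2O | target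

**Step count and risks**

Total steps: 18. Longest linear sequence: 12 (steps 1 to 10, 17 and 18); the ring A branch (steps 11 to 16) joins at step 17.

Step 4 (cyclodimerisation). What may go wrong: chain growth instead of ring closure, loss of Z geometry in the β-formyl alkenylmetal species, reductive pinacol-type coupling of the enal by divalent chromium with TMSCl, or poor catalyst control in the second addition so that the meso isomer dominates. Fallback (known chemistry, from 4, back at 9): ring B would be assembled stepwise from two C4 pieces.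
- Iodo alcohol 4 would be silylated (TESCl, imidazole) to tert-butyl{[(2Z)-2-iodo-4-(triethylsilyloxy)but-2-en-1-yl]oxy}dimethylsilane F1.
- Iodine–lithium exchange (t-BuLi, Et2O, −78 °C) and acylation with the Weinreb ynamide 4-{[tert-butyl(dimethyl)silyl]oxy}-N-methoxy-N-methylbut-2-ynamide F2 would give the cross-conjugated ynone (5Z)-1-{[tert-butyl(dimethyl)silyl]oxy}-5-({[tert-butyl(dimethyl)silyl]oxy}methyl)-7-(triethylsilyloxy)hept-5-en-2-yn-4-one F3. F2 comes from tert-butyldimethyl(prop-2-yn-1-yloxy)silane, n-BuLi and N-methoxy-N-methylcarbamoyl chloride.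
- Noyori asymmetric transfer hydrogenation (RuCl(p-cymene)[(R,R)-TsDPEN], i-PrOH) would set the carbinol in (4S,5Z)-1-{[tert-butyl(dimethyl)silyl]oxy}-5-({[tert-butyl(dimethyl)silyl]oxy}methyl)-7-(triethylsilyloxy)hept-5-en-2-yn-4-ol F4.
- Red-Al then I2 would give (2Z,4S,5Z)-1-{[tert-butyl(dimethyl)silyl]oxy}-2-iodo-5-({[tert-butyl(dimethyl)silyl]oxy}methyl)-7-(triethylsilyloxy)hepta-2,5-dien-4-ol F5, and TBSOTf/2,6-lutidine its tert-butyldimethylsilyl ether F6.
- Direct Swern oxidation of the primary triethylsilyl ether would give (2Z,4S,5Z)-4,7-bis{[tert-butyl(dimethyl)silyl]oxy}-3-({[tert-butyl(dimethyl)silyl]oxy}methyl)-6-iodohepta-2,5-dienal F7.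
- A stoichiometric intramolecular Nozaki–Hiyama–Kishi reaction (CrCl2, NiCl2 cat., DMSO) would close the same ring bond to (1S,4S)-4-{[tert-butyl(dimethyl)silyl]oxy}-2,5-bis({[tert-butyl(dimethyl)silyl]oxy}methyl)cyclohexa-2,5-dien-1-ol F8, cis by the same A(1,2) argument, and TBSOTf/2,6-lutidine returns the route at 9.

Step 8 (alkynylation). What may go wrong: the catalyst's facial preference is overridden by the neighbouring ring stereocentre, giving poor selectivity at the new carbinol, or base-induced aromatisation of the dienal competes. Fallback (from 11, back at 12): addition of 1-propynylmagnesium bromide (THF, −78 °C) would give 1-[(3S,6S)-3,6-bis{[tert-butyl(dimethyl)silyl]oxy}-4-({[tert-butyl(dimethyl)silyl]oxy}methyl)cyclohexa-1,4-dien-1-yl]but-2-yn-1-ol as a mixture of carbinol epimers F9. MnO2 oxidation would give the ynone 1-[(3S,6S)-3,6-bis{[tert-butyl(dimethyl)silyl]oxy}-4-({[tert-butyl(dimethyl)silyl]oxy}methyl)cyclohexa-1,4-dien-1-yl]but-2-yn-1-one F10. Noyori asymmetric transfer hydrogenation (RuCl(p-cymene)[(R,R)-TsDPEN], i-PrOH), in which the alkyne takes the place of the flat group, would then set the carbinol under reagent control and give 12.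

Step 10 (directed epoxidation). What may go wrong: oxidation of the doubly allylic carbinol to the ketone instead of oxygen transfer, attack at the iodoalkene, or erosion of facial selectivity. Fallback (from 12, back at 15): the order would be changed so that the epoxidation meets only one olefin next to a free hydroxyl. VO(acac)2/t-BuOOH on the propargylic alcohol 12 (the alkyne is inert) would give (1S)-1-[(1S,2S,5R,6S)-2,5-bis{[tert-butyl(dimethyl)silyl]oxy}-4-({[tert-butyl(dimethyl)silyl]oxy}methyl)-7-oxabicyclo[4.1.0]hept-3-en-1-yl]but-2-yn-1-ol F11. Because the hydride reagent of step 9 would open this epoxy alcohol, the alkyne would instead undergo ruthenium-catalysed trans-hydrosilylation ([Cp*Ru(MeCN)3]PF6, Et3SiH, CH2Cl2; silicon to the distal carbon) to (1S,2Z)-1-[(1S,2S,5R,6S)-2,5-bis{[tert-butyl(dimethyl)silyl]oxy}-4-({[tert-butyl(dimethyl)silyl]oxy}methyl)-7-oxabicyclo[4.1.0]hept-3-en-1-yl]-3-(triethylsilyl)but-2-en-1-ol F12. Iododesilylation with retention (N-iodosuccinimide, (CF3)2CHOH, 0 °C) then gives 15.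

Further compounds
F1 | step 4 | tert-butyl{[(2Z)-2-iodo-4-(triethylsilyloxy)but-2-en-1-yl]oxy}dimethylsilane | CC[Si](CC)(CC)OC/C=C(\I)CO[Si](C)(C)C(C)(C)C
F2 | step 4 | 4-{[tert-butyl(dimethyl)silyl]oxy}-N-methoxy-N-methylbut-2-ynamide | CON(C)C(=O)C#CCO[Si](C)(C)C(C)(C)C
F3 | step 4 | (5Z)-1-{[tert-butyl(dimethyl)silyl]oxy}-5-({[tert-butyl(dimethyl)silyl]oxy}methyl)-7-(triethylsilyloxy)hept-5-en-2-yn-4-one | CC[Si](CC)(CC)OC/C=C(CO[Si](C)(C)C(C)(C)C)\C(=O)C#CCO[Si](C)(C)C(C)(C)C
F4 | step 4 | (4S,5Z)-1-{[tert-butyl(dimethyl)silyl]oxy}-5-({[tert-butyl(dimethyl)silyl]oxy}methyl)-7-(triethylsilyloxy)hept-5-en-2-yn-4-ol | CC[Si](CC)(CC)OC/C=C(CO[Si](C)(C)C(C)(C)C)\[C@@H](O)C#CCO[Si](C)(C)C(C)(C)C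
F5 | step 4 | (2Z,4S,5Z)-1-{[tert-butyl(dimethyl)silyl]oxy}-2-iodo-5-({[tert-butyl(dimethyl)silyl]oxy}methyl)-7-(triethylsilyloxy)hepta-2,5-dien-4-ol | CC[Si](CC)(CC)OC/C=C(CO[Si](C)(C)C(C)(C)C)\[C@@H](O)/C=C(\I)CO[Si](C)(C)C(C)(C)C
F6 | step 4 | tert-butyldimethylsilyl ether of F5 at the secondary carbinol | CC[Si](CC)(CC)OC/C=C(CO[Si](C)(C)C(C)(C)C)\[C@@H](O[Si](C)(C)C(C)(C)C)/C=C(\I)CO[Si](C)(C)C(C)(C)C
F7 | step 4 | (2Z,4S,5Z)-4,7-bis{[tert-butyl(dimethyl)silyl]oxy}-3-({[tert-butyl(dimethyl)silyl]oxy}methyl)-6-iodohepta-2,5-dienal | O=C/C=C(CO[Si](C)(C)C(C)(C)C)\[C@@H](O[Si](C)(C)C(C)(C)C)/C=C(\I)CO[Si](C)(C)C(C)(C)C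
F8 | step 4 | (1S,4S)-4-{[tert-butyl(dimethyl)silyl]oxy}-2,5-bis({[tert-butyl(dimethyl)silyl]oxy}methyl)cyclohexa-2,5-dien-1-ol | O[C@@H]1C(CO[Si](C)(C)C(C)(C)C)=C[C@H](O[Si](C)(C)C(C)(C)C)C(CO[Si](C)(C)C(C)(C)C)=C1
F9 | step 8 | 1-[(3S,6S)-3,6-bis{[tert-butyl(dimethyl)silyl]oxy}-4-({[tert-butyl(dimethyl)silyl]oxy}methyl)cyclohexa-1,4-dien-1-yl]but-2-yn-1-ol, mixture of carbinol epimers | CC#CC(O)C1=C[C@H](O[Si](C)(C)C(C)(C)C)C(CO[Si](C)(C)C(C)(C)C)=C[C@@H]1O[Si](C)(C)C(C)(C)C
F10 | step 8 | 1-[(3S,6S)-3,6-bis{[tert-butyl(dimethyl)silyl]oxy}-4-({[tert-butyl(dimethyl)silyl]oxy}methyl)cyclohexa-1,4-dien-1-yl]but-2-yn-1-one | CC#CC(=O)C1=C[C@H](O[Si](C)(C)C(C)(C)C)C(CO[Si](C)(C)C(C)(C)C)=C[C@@H]1O[Si](C)(C)C(C)(C)C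
F11 | step 10 | (1S)-1-[(1S,2S,5R,6S)-2,5-bis{[tert-butyl(dimethyl)silyl]oxy}-4-({[tert-butyl(dimethyl)silyl]oxy}methyl)-7-oxabicyclo[4.1.0]hept-3-en-1-yl]but-2-yn-1-ol | CC#C[C@H](O)[C@]12O[C@H]1[C@H](O[Si](C)(C)C(C)(C)C)C(CO[Si](C)(C)C(C)(C)C)=C[C@@H]2O[Si](C)(C)C(C)(C)C
F12 | step 10 | (1S,2Z)-1-[(1S,2S,5R,6S)-2,5-bis{[tert-butyl(dimethyl)silyl]oxy}-4-({[tert-butyl(dimethyl)silyl]oxy}methyl)-7-oxabicyclo[4.1.0]hept-3-en-1-yl]-3-(triethylsilyl)but-2-en-1-ol | CC[Si](CC)(CC)/C(C)=C\[C@H](O)[C@]12O[C@H]1[C@H](O[Si](C)(C)C(C)(C)C)C(CO[Si](C)(C)C(C)(C)C)=C[C@@H]2O[Si](C)(C)C(C)(C)C
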